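**Retrosynthetic overview**

- The strategy rests on the skipped diene C8=C9–C10–C11=C12 of the 14-membered carbocycle (ring atoms C1–C14). C10 is the only doubly allylic CH2, so the vinyl–allyl bond C9–C10 is cut to a seco chain with a (Z)-alkenylstannane at C9 and an allylic chloride at C10. This single ring is closed last.
- The seco chain is cut at C3=C4 by Horner–Wadsworth–Emmons olefination into aldehyde fragment A (C1–C3, C10–C14) and phosphonate fragment B (C4–C9, C18). C2–O comes from L-proline aminoxylation of the aldehyde.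
- Fragment A comes from (S)-limonene (sets C1) by ring ozonolysis, alkyne homologation, trans-hydroalumination/iodination and methyl cross-coupling (E C11=C12).
- Fragment B comes from an ynone by asymmetric transfer hydrogenation (sets C7) and anti-carbomagnesiation/iodination (Z C8=C9).
- After ring closure only the C7 silyl ether is removed.

Key step: step 20

Remark on the chemistry: the ring is numbered from the isopropenyl-bearing C1 through the acetoxy-bearing C2 to C14, and C18 is the acetoxymethyl carbon on C4. The C9 alkenyl group is carried as the iodide through the fragment union and exchanged for tin only after the copper-mediated N–O cleavage.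

**Fragment A**

Step 1
Reactants: 1 (S)-(−)-limonene
Product: 4 (5S)-7,7-dimethoxy-5-(prop-1-en-2-yl)heptan-2-one, via hydroperoxy methoxy aldehyde 2 (not isolated), via hydroperoxy methoxy acetal 3 (not isolated)
Conditions: O3 (1.0 equiv), CH2Cl2/MeOH, −78 °C; TsOH·H2O (cat.), rt; NaHCO3; Me2S, rt
Reagents that add atoms: ozone [O-][O+]=O; methanol CO
Why: Terminally differentiating ozonolysis: ozone should attack the electron-richer trisubstituted ring alkene before the isopropenyl group, methanol traps the ketone-side carbonyl oxide as the methoxy hydroperoxide while the aldehyde is acetalised under acid, and sulfide reduction then releases only the ketone; the stereocentre is not involved.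

Step 2
Reactants: 4 (5S)-7,7-dimethoxy-5-(prop-1-en-2-yl)heptan-2-one
Product: 7 (6S)-8,8-dimethoxy-6-(prop-1-en-2-yl)oct-2-yn-1-ol, via enol diethyl phosphate 5 (not isolated), via lithium acetylide 6 (not isolated)
Conditions: LiN(i-Pr)2 (1.1 equiv), THF, −78 °C; ClP(O)(OEt)2, −78 °C → rt; LiN(i-Pr)2 (2.3 equiv), −78 °C → rt; (CH2O)n, 0 °C → rt
Reagents that add atoms: formaldehyde (from paraformaldehyde) C=O
Why: Enol phosphate route from a methyl ketone to a terminal alkyne: kinetic deprotonation on the methyl side, O-phosphorylation and base-induced elimination give the acetylide, which is hydroxymethylated in the same flask by addition to formaldehyde (this carbon becomes C10).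

Step 3
Reactants: 7 (6S)-8,8-dimethoxy-6-(prop-1-en-2-yl)oct-2-yn-1-ol
Product: 9 (2Z,6S)-3-iodo-8,8-dimethoxy-6-(prop-1-en-2-yl)oct-2-en-1-ol, via cyclic alkenylalanate 8 (not isolated)
Conditions: NaAlH2(OCH2CH2OMe)2 (1.6 equiv), THF, 0 °C → rt; EtOAc; I2, −78 °C → 0 °C
Reagents that add atoms: iodine [I][I]
Why: Hydroxyl-directed trans-hydroalumination of a propargylic alcohol: aluminium is delivered to the distal alkyne carbon (future C12) within a five-membered alkoxyalanate, so iodinolysis with retention gives the iodide cis to CH2OH (Z), and the acetal and isopropenyl group are not reducible.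

Step 4
Reactants: 9 (2Z,6S)-3-iodo-8,8-dimethoxy-6-(prop-1-en-2-yl)oct-2-en-1-ol
Product: 10 (2E,6S)-8,8-dimethoxy-3-methyl-6-(prop-1-en-2-yl)oct-2-en-1-ol
Conditions: MeZnCl (3 equiv), Pd(PPh3)4 (5 mol%), THF, 0 °C → rt
Reagents that add atoms: methylzinc chloride C[Zn]Cl
Why: Negishi cross-coupling: oxidative addition of zerovalent palladium into the alkenyl C–I bond, methyl transfer from zinc and reductive elimination all proceed with retention, so the Z iodide becomes the E trisubstituted alkene C11=C12 with the chain trans to C10.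

Step 5
Reactants: 10 (2E,6S)-8,8-dimethoxy-3-methyl-6-(prop-1-en-2-yl)oct-2-en-1-ol
Product: 11 1-({[(2E,6S)-8,8-dimethoxy-3-methyl-6-(prop-1-en-2-yl)oct-2-en-1-yl]oxy}methyl)-4-methoxybenzene
Conditions: NaH, 4-MeOC6H4CH2Cl, Bu4NI (cat.), THF/DMF, 0 °C → rt
Reagents that add atoms: 4-methoxybenzyl chloride COc1ccc(CCl)cc1
Why: Williamson etherification of the primary allylic alkoxide with a benzylic chloride under iodide catalysis; the acetal and both alkenes are inert to NaH.

Step 6
Reactants: 11 1-({[(2E,6S)-8,8-dimethoxy-3-methyl-6-(prop-1-en-2-yl)oct-2-en-1-yl]oxy}methyl)-4-methoxybenzene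
Product: 12 (3S,6E)-8-[(4-methoxybenzyl)oxy]-6-methyl-3-(prop-1-en-2-yl)oct-6-enal
Conditions: TsOH·H2O (cat.), acetone/H2O, rt
Reagents that add atoms: water O
Why: Acid-catalysed acetal hydrolysis: a dimethyl acetal of an aliphatic aldehyde is cleaved under conditions too mild to protonate the isopropenyl group or cleave the 4-methoxybenzyl ether, and the stereocentre is beta to the carbonyl and cannot epimerise.

**Fragment B**

Step 7
Reactants: 13 3-chloropropanoyl chloride; 14 bis(trimethylsilyl)acetylene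
Product: 15 5-chloro-1-(trimethylsilyl)pent-1-yn-3-one
Conditions: AlCl3 (1.1 equiv), CH2Cl2, 0 °C
Reagents that add atoms: none
Why: Friedel–Crafts-type acylation of an alkynylsilane: the acylium ion attacks ipso to silicon (beta-silyl stabilisation) and chloride removes that silyl group, giving the mono-silylated ynone.

Step 8
Reactants: 15 5-chloro-1-(trimethylsilyl)pent-1-yn-3-one
Product: 16 (3S)-5-chloro-1-(trimethylsilyl)pent-1-yn-3-ol
Conditions: Ru[(S,S)-TsDPEN](p-cymene) (1 mol%), i-PrOH, rt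
Reagents that add atoms: none
Why: Noyori asymmetric transfer hydrogenation of an alkynyl ketone: the preformed 16-electron amido catalyst works without added base (so HCl is not lost from the beta-chloro ketone), and with the (S,S) ligand hydride is delivered to the face that gives the (S)-propargylic alcohol, the alkyne acting as the pi-substituent; this sets C7.

Step 9
Reactants: 16 (3S)-5-chloro-1-(trimethylsilyl)pent-1-yn-3-ol
Product: 17 (3S)-5-chloropent-1-yn-3-ol
Conditions: K2CO3 (0.2 equiv), MeOH, 0 °C → rt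
Reagents that add atoms: none
Why: Base-catalysed methanolysis of the alkynyl C–Si bond (protodesilylation); the 1,3-chlorohydrin should not close to an oxetane under these mild conditions.

Step 10
Reactants: 17 (3S)-5-chloropent-1-yn-3-ol
Product: 19 (1Z,3S)-5-chloro-1-iodo-2-methylpent-1-en-3-ol, via cyclic alkenylmagnesium alkoxide 18 (not isolated)
Conditions: MeMgBr (3.5 equiv), CuI (0.2 equiv), Et2O/THF, −10 °C → rt; I2, −40 °C → 0 °C
Reagents that add atoms: methylmagnesium bromide C[Mg]Br; iodine [I][I]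
Why: Copper-catalysed anti-carbomagnesiation of a propargylic alkoxide: the magnesium alkoxide directs methyl to the proximal carbon (C8) and magnesium to the terminal carbon (C9) within a five-membered chelate, so the C–Mg bond is cis to the carbinol carbon and iodinolysis with retention gives the Z alkenyl iodide; the primary alkyl chloride should not couple with the Grignard reagent at this temperature.

Step 11
Reactants: 19 (1Z,3S)-5-chloro-1-iodo-2-methylpent-1-en-3-ol
Product: 20 {[(1Z,3S)-5-chloro-1-iodo-2-methylpent-1-en-3-yl]oxy}triethylsilane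
Conditions: Et3SiCl, imidazole, DMF, 0 °C → rt
Reagents that add atoms: chlorotriethylsilane CC[Si](Cl)(CC)CC
Why: Silylation of a secondary alcohol with a silyl chloride under imidazole (nucleophilic) catalysis.

Step 12
Reactants: 20 {[(1Z,3S)-5-chloro-1-iodo-2-methylpent-1-en-3-yl]oxy}triethylsilane; 21 triethyl phosphonoacetate
Product: 23 ethyl (5S,6Z)-2-(diethoxyphosphoryl)-7-iodo-6-methyl-5-(triethylsilyloxy)hept-6-enoate (both C2 epimers), via alkyl iodide 22 (not isolated)
Conditions: 21 (2.2 equiv), NaH (2.0 equiv), DMSO, rt; then 20, NaI (1 equiv), 60 °C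
Reagents that add atoms: none
Why: SN2 alkylation of a stabilised phosphonate carbanion after in situ Finkelstein exchange of the primary chloride for iodide; excess phosphonate salt suppresses dialkylation and the alkenyl iodide cannot eliminate because C8 bears no hydrogen.

**Union and end game**

Step 13
Reactants: 12 (3S,6E)-8-[(4-methoxybenzyl)oxy]-6-methyl-3-(prop-1-en-2-yl)oct-6-enal; 23 ethyl (5S,6Z)-2-(diethoxyphosphoryl)-7-iodo-6-methyl-5-(triethylsilyloxy)hept-6-enoate
Product: 25 ethyl (2E,4S,5R,8E)-2-[(3S,4Z)-5-iodo-4-methyl-3-(triethylsilyloxy)pent-4-en-1-yl]-10-[(4-methoxybenzyl)oxy]-8-methyl-4-[(phenylamino)oxy]-5-(prop-1-en-2-yl)deca-2,8-dienoate, via alpha-aminooxy aldehyde 24 (not isolated)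
Conditions: PhNO (1.1 equiv), L-proline (20 mol%), MeCN, −20 °C; then 23 (1.2 equiv), LiCl, DBU, MeCN, 0 °C → rt
Reagents that add atoms: nitrosobenzene O=Nc1ccccc1
Why: Proline-catalysed alpha-aminoxylation followed by Horner–Wadsworth–Emmons olefination: the (E)-enamine of 12 with L-proline attacks the nitroso oxygen on the face to which the carboxylic acid directs it by hydrogen bonding, giving the (2R) aldehyde that corresponds to (2S) at C2 of the target (catalyst control over the neighbouring C1 centre), and the lithium-chelated phosphonate carbanion should then give the E trisubstituted enoate (C2 cis to C5) under the mild LiCl/DBU conditions before the labile aldehyde can epimerise.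

Step 14
Reactants: 25 the gamma-aminooxy enoate of step 13
Product: 26 ethyl (2E,4S,5R,8E)-4-hydroxy-2-[(3S,4Z)-5-iodo-4-methyl-3-(triethylsilyloxy)pent-4-en-1-yl]-10-[(4-methoxybenzyl)oxy]-8-methyl-5-(prop-1-en-2-yl)deca-2,8-dienoate
Conditions: Cu(OAc)2 (30 mol%), EtOH, rt
Reagents that add atoms: none
Why: Copper-catalysed N–O bond cleavage of an O-alkyl-N-arylhydroxylamine, a neutral method that should leave the C2 centre, the enoate, the silyl ether and the alkenyl iodide untouched; the E geometry prevents lactonisation of the gamma-hydroxy ester.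

Step 15
Reactants: 26 the gamma-hydroxy enoate of step 14
Product: 27 (2E,4S,5R,8E)-2-[(3S,4Z)-5-iodo-4-methyl-3-(triethylsilyloxy)pent-4-en-1-yl]-10-[(4-methoxybenzyl)oxy]-8-methyl-5-(prop-1-en-2-yl)deca-2,8-diene-1,4-diol
Conditions: i-Bu2AlH (4.5 equiv), CH2Cl2, −78 °C → −20 °C
Reagents that add atoms: none
Why: Hydride reduction of an alpha,beta-unsaturated ester to the allylic alcohol by 1,2-addition; i-Bu2AlH at low temperature does not touch the alkenyl iodide or the ethers.

Step 16
Reactants: 27 the C2,C18-diol alkenyl iodide of step 15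
Product: 28 (2E,4S,5R,8E)-10-[(4-methoxybenzyl)oxy]-8-methyl-2-[(3S,4Z)-4-methyl-3-(triethylsilyloxy)-5-(tributylstannyl)pent-4-en-1-yl]-5-(prop-1-en-2-yl)deca-2,8-diene-1,4-diol
Conditions: (Bu3Sn)2 (2 equiv), Pd(PPh3)4 (5 mol%), i-Pr2NEt, toluene, 80 °C
Reagents that add atoms: hexabutylditin CCCC[Sn](CCCC)(CCCC)[Sn](CCCC)(CCCC)CCCC
Why: Palladium-catalysed stannylation of an alkenyl iodide with a distannane (oxidative addition, Sn–Sn transmetalation, C–Sn reductive elimination) with retention of the Z geometry; free allylic alcohols and the benzylic ether are not ionised by zerovalent palladium.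

Step 17
Reactants: 28 the C2,C18-diol alkenylstannane of step 16
Product: 29 (2E,4S,5R,8E)-10-[(4-methoxybenzyl)oxy]-8-methyl-2-[(3S,4Z)-4-methyl-3-(triethylsilyloxy)-5-(tributylstannyl)pent-4-en-1-yl]-5-(prop-1-en-2-yl)deca-2,8-diene-1,4-diyl diacetate
Conditions: Ac2O, pyridine, DMAP (cat.), CH2Cl2, 0 °C → rt
Reagents that add atoms: acetic anhydride CC(=O)OC(C)=O
Why: Nucleophile-catalysed (DMAP) acylation of the primary C18 and secondary C2 allylic alcohols; the alkenylstannane and the silyl ether tolerate the basic medium.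

Step 18
Reactants: 29 the diacetate of step 17
Product: 30 (2E,4S,5R,8E)-10-hydroxy-8-methyl-2-[(3S,4Z)-4-methyl-3-(triethylsilyloxy)-5-(tributylstannyl)pent-4-en-1-yl]-5-(prop-1-en-2-yl)deca-2,8-diene-1,4-diyl diacetate
Conditions: DDQ (1.3 equiv), CH2Cl2/pH 7 buffer, 0 °C
Reagents that add atoms: none
Why: Oxidative cleavage of a 4-methoxybenzyl ether by DDQ (hydride abstraction to the oxocarbenium ion, then hydrolysis), run buffered and cold to spare the triethylsilyl ether and the alkenylstannane.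

Step 19
Reactants: 30 the C10 allylic alcohol of step 18
Product: 32 (2E,4S,5R,8E)-10-chloro-8-methyl-2-[(3S,4Z)-4-methyl-3-(triethylsilyloxy)-5-(tributylstannyl)pent-4-en-1-yl]-5-(prop-1-en-2-yl)deca-2,8-diene-1,4-diyl diacetate, via allylic methanesulfonate 31 (not isolated)
Conditions: MsCl, 2,4,6-collidine, LiCl, DMF, 0 °C
Reagents that add atoms: lithium chloride [Li+].[Cl-]
Why: Mesylation of the primary allylic alcohol and SN2 displacement by chloride in the same flask (no SN2' at the fully substituted C12), which keeps the E geometry and uses no electrophilic halogen that could cleave the C–Sn bond.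

Step 20
Reactants: 32 the seco chain with the C10 allylic chloride and the C9 (Z)-alkenyl tributylstannane
Product: 33 (1R,2S,3E,7S,8Z,11E)-2-acetoxy-4-(acetoxymethyl)-8,12-dimethyl-1-(prop-1-en-2-yl)-7-(triethylsilyloxy)cyclotetradeca-3,8,11-triene
Conditions: Pd2(dba)3 (20 mol%), AsPh3 (80 mol%), degassed DMF/THF, 1 mM final concentration, syringe-pump addition, 40 °C
Reagents that add atoms: none
Why: Zerovalent palladium ionises the primary allylic chloride at C10 to the η3-allyl spanning C10–C12, the (Z)-alkenyl group at C9 moves from tin to palladium with retention, and reductive elimination joins C9 to C10; the closest known reaction type is the intramolecular Stille coupling of an alkenylstannane with an allylic halide used to close macrocycles at a skipped diene. The single ring, the 14-membered carbocycle, closes end to end between the two chain termini under high dilution. No stereocentre is formed; C1, C2 and C7 are spectators, and both trisubstituted alkene geometries are carried in: Z at C8=C9 by retention at tin, E at C11=C12 because the allyl unit keeps its geometry as long as palladium does not sigma-bond to the fully substituted C12. Coupling at C10 and not C12 should follow from reductive elimination at the unsubstituted allyl terminus. Ionisation of the chloride in preference to the C2 and C18 allylic acetates should be secured by the much faster oxidative addition of the chloride with the weakly donating AsPh3 ligand near room temperature. The neutral medium should leave the new 1,4-diene unconjugated.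

Step 21
Reactants: 33 the C7 triethylsilyl ether of the target
Product: 34 (1R,2S,3E,7S,8Z,11E)-2-acetoxy-4-(acetoxymethyl)-7-hydroxy-8,12-dimethyl-1-(prop-1-en-2-yl)cyclotetradeca-3,8,11-triene (CNP0097266.2)
Conditions: HF·pyridine, pyridine, THF, 0 °C → rt
Reagents that add atoms: none
Why: Fluoride-mediated cleavage of the triethylsilyl ether; buffered HF·pyridine should neither hydrolyse nor migrate the two acetates and leaves the skipped diene untouched.

**Compound list**

1 | (S)-(−)-limonene | CC1=CC[C@H](CC1)C(C)=C | starting material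
2 | (3S)-6-hydroperoxy-6-methoxy-3-(prop-1-en-2-yl)heptanal (C6 epimers) | COC(C)(OO)CC[C@@H](CC=O)C(C)=C | intermediate
3 | (5S)-2-hydroperoxy-2,7,7-trimethoxy-5-(prop-1-en-2-yl)heptane (C2 epimers) | COC(C)(OO)CC[C@@H](CC(OC)OC)C(C)=C | intermediate
4 | (5S)-7,7-dimethoxy-5-(prop-1-en-2-yl)heptan-2-one | CC(=O)CC[C@@H](CC(OC)OC)C(C)=C | intermediate
5 | diethyl (5S)-7,7-dimethoxy-5-(prop-1-en-2-yl)hept-1-en-2-yl phosphate | C=C(OP(=O)(OCC)OCC)CC[C@@H](CC(OC)OC)C(C)=C | intermediate
6 | [(5S)-7,7-dimethoxy-5-(prop-1-en-2-yl)hept-1-yn-1-yl]lithium | [Li]C#CCC[C@@H](CC(OC)OC)C(C)=C | intermediate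
7 | (6S)-8,8-dimethoxy-6-(prop-1-en-2-yl)oct-2-yn-1-ol | OCC#CCC[C@@H](CC(OC)OC)C(C)=C | intermediate
8 | sodium cyclic alkoxy(alkenyl)bis(2-methoxyethoxy)aluminate from 7 (Al on the future C12, O–Al five-membered ring) | [Na+].COCCO[Al-]1(OCCOC)OCC=C1CC[C@@H](CC(OC)OC)C(C)=C | intermediate
9 | (2Z,6S)-3-iodo-8,8-dimethoxy-6-(prop-1-en-2-yl)oct-2-en-1-ol | OC/C=C(\I)CC[C@@H](CC(OC)OC)C(C)=C | intermediate
10 | (2E,6S)-8,8-dimethoxy-3-methyl-6-(prop-1-en-2-yl)oct-2-en-1-ol | OC/C=C(\C)CC[C@@H](CC(OC)OC)C(C)=C | intermediate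
11 | 1-({[(2E,6S)-8,8-dimethoxy-3-methyl-6-(prop-1-en-2-yl)oct-2-en-1-yl]oxy}methyl)-4-methoxybenzene | COc1ccc(COC/C=C(\C)CC[C@@H](CC(OC)OC)C(C)=C)cc1 | intermediate
12 | (3S,6E)-8-[(4-methoxybenzyl)oxy]-6-methyl-3-(prop-1-en-2-yl)oct-6-enal | COc1ccc(COC/C=C(\C)CC[C@@H](CC=O)C(C)=C)cc1 | intermediate
13 | 3-chloropropanoyl chloride | ClCCC(Cl)=O | starting material
14 | bis(trimethylsilyl)acetylene | C[Si](C)(C)C#C[Si](C)(C)C | starting material
15 | 5-chloro-1-(trimethylsilyl)pent-1-yn-3-one | ClCCC(=O)C#C[Si](C)(C)C | intermediate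
16 | (3S)-5-chloro-1-(trimethylsilyl)pent-1-yn-3-ol | ClCC[C@H](O)C#C[Si](C)(C)C | intermediate
17 | (3S)-5-chloropent-1-yn-3-ol | ClCC[C@H](O)C#C | intermediate
18 | (5S)-5-(2-chloroethyl)-4-methyl-2,5-dihydro-1,2-oxamagnesole (cyclic alkenylmagnesium alkoxide) | ClCC[C@@H]1O[Mg]C=C1C | intermediate
19 | (1Z,3S)-5-chloro-1-iodo-2-methylpent-1-en-3-ol | ClCC[C@H](O)/C(C)=C\I | intermediate
20 | {[(1Z,3S)-5-chloro-1-iodo-2-methylpent-1-en-3-yl]oxy}triethylsilane | ClCC[C@H](O[Si](CC)(CC)CC)/C(C)=C\I | intermediate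
21 | triethyl phosphonoacetate | CCOC(=O)CP(=O)(OCC)OCC | starting material
22 | {[(1Z,3S)-1,5-diiodo-2-methylpent-1-en-3-yl]oxy}triethylsilane | ICC[C@H](O[Si](CC)(CC)CC)/C(C)=C\I | intermediate
23 | ethyl (5S,6Z)-2-(diethoxyphosphoryl)-7-iodo-6-methyl-5-(triethylsilyloxy)hept-6-enoate (both C2 epimers) | CCOC(=O)C(CC[C@H](O[Si](CC)(CC)CC)/C(C)=C\I)P(=O)(OCC)OCC | intermediate
24 | (2R,3R,6E)-8-[(4-methoxybenzyl)oxy]-6-methyl-2-[(phenylamino)oxy]-3-(prop-1-en-2-yl)oct-6-enal | COc1ccc(COC/C=C(C)/CC[C@H](C(C)=C)[C@@H](ONc2ccccc2)C=O)cc1 | intermediate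
25 | ethyl (2E,4S,5R,8E)-2-[(3S,4Z)-5-iodo-4-methyl-3-(triethylsilyloxy)pent-4-en-1-yl]-10-[(4-methoxybenzyl)oxy]-8-methyl-4-[(phenylamino)oxy]-5-(prop-1-en-2-yl)deca-2,8-dienoate | COc1ccc(COC/C=C(C)/CC[C@H](C(C)=C)[C@@H](ONc2ccccc2)/C=C(C(=O)OCC)\CC[C@H](O[Si](CC)(CC)CC)/C(C)=C\I)cc1 | intermediate
26 | ethyl (2E,4S,5R,8E)-4-hydroxy-2-[(3S,4Z)-5-iodo-4-methyl-3-(triethylsilyloxy)pent-4-en-1-yl]-10-[(4-methoxybenzyl)oxy]-8-methyl-5-(prop-1-en-2-yl)deca-2,8-dienoate | COc1ccc(COC/C=C(C)/CC[C@H](C(C)=C)[C@@H](O)/C=C(C(=O)OCC)\CC[C@H](O[Si](CC)(CC)CC)/C(C)=C\I)cc1 | intermediate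
27 | (2E,4S,5R,8E)-2-[(3S,4Z)-5-iodo-4-methyl-3-(triethylsilyloxy)pent-4-en-1-yl]-10-[(4-methoxybenzyl)oxy]-8-methyl-5-(prop-1-en-2-yl)deca-2,8-diene-1,4-diol | COc1ccc(COC/C=C(C)/CC[C@H](C(C)=C)[C@@H](O)/C=C(CO)\CC[C@H](O[Si](CC)(CC)CC)/C(C)=C\I)cc1 | intermediate
28 | (2E,4S,5R,8E)-10-[(4-methoxybenzyl)oxy]-8-methyl-2-[(3S,4Z)-4-methyl-3-(triethylsilyloxy)-5-(tributylstannyl)pent-4-en-1-yl]-5-(prop-1-en-2-yl)deca-2,8-diene-1,4-diol | COc1ccc(COC/C=C(C)/CC[C@H](C(C)=C)[C@@H](O)/C=C(CO)\CC[C@H](O[Si](CC)(CC)CC)/C(C)=C\[Sn](CCCC)(CCCC)CCCC)cc1 | intermediate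
29 | (2E,4S,5R,8E)-10-[(4-methoxybenzyl)oxy]-8-methyl-2-[(3S,4Z)-4-methyl-3-(triethylsilyloxy)-5-(tributylstannyl)pent-4-en-1-yl]-5-(prop-1-en-2-yl)deca-2,8-diene-1,4-diyl diacetate | COc1ccc(COC/C=C(C)/CC[C@H](C(C)=C)[C@@H](OC(C)=O)/C=C(COC(C)=O)\CC[C@H](O[Si](CC)(CC)CC)/C(C)=C\[Sn](CCCC)(CCCC)CCCC)cc1 | intermediate
30 | (2E,4S,5R,8E)-10-hydroxy-8-methyl-2-[(3S,4Z)-4-methyl-3-(triethylsilyloxy)-5-(tributylstannyl)pent-4-en-1-yl]-5-(prop-1-en-2-yl)deca-2,8-diene-1,4-diyl diacetate | OC/C=C(C)/CC[C@H](C(C)=C)[C@@H](OC(C)=O)/C=C(COC(C)=O)\CC[C@H](O[Si](CC)(CC)CC)/C(C)=C\[Sn](CCCC)(CCCC)CCCC | intermediate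
31 | (2E,4S,5R,8E)-10-(methanesulfonyloxy)-8-methyl-2-[(3S,4Z)-4-methyl-3-(triethylsilyloxy)-5-(tributylstannyl)pent-4-en-1-yl]-5-(prop-1-en-2-yl)deca-2,8-diene-1,4-diyl diacetate | CS(=O)(=O)OC/C=C(C)/CC[C@H](C(C)=C)[C@@H](OC(C)=O)/C=C(COC(C)=O)\CC[C@H](O[Si](CC)(CC)CC)/C(C)=C\[Sn](CCCC)(CCCC)CCCC | intermediate
32 | (2E,4S,5R,8E)-10-chloro-8-methyl-2-[(3S,4Z)-4-methyl-3-(triethylsilyloxy)-5-(tributylstannyl)pent-4-en-1-yl]-5-(prop-1-en-2-yl)deca-2,8-diene-1,4-diyl diacetate (seco chain, key-step precursor) | ClC/C=C(C)/CC[C@H](C(C)=C)[C@@H](OC(C)=O)/C=C(COC(C)=O)\CC[C@H](O[Si](CC)(CC)CC)/C(C)=C\[Sn](CCCC)(CCCC)CCCC | intermediate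
33 | (1R,2S,3E,7S,8Z,11E)-2-acetoxy-4-(acetoxymethyl)-8,12-dimethyl-1-(prop-1-en-2-yl)-7-(triethylsilyloxy)cyclotetradeca-3,8,11-triene | C=C(C)[C@H]1CC/C(C)=C/C/C=C(/C)[C@@H](O[Si](CC)(CC)CC)CC/C(COC(C)=O)=C\[C@@H]1OC(C)=O | intermediate
34 | (1R,2S,3E,7S,8Z,11E)-2-acetoxy-4-(acetoxymethyl)-7-hydroxy-8,12-dimethyl-1-(prop-1-en-2-yl)cyclotetradeca-3,8,11-triene (CNP0097266.2) | C=C(C)[C@H]1CC/C(C)=C/C/C=C(/C)[C@@H](O)CC/C(COC(C)=O)=C\[C@@H]1OC(C)=O | target

**Step count and risk**

Total step count: 21 (fragment A steps 1–6, fragment B steps 7–12, union and end game steps 13–21).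
Longest linear sequence: 15 steps (steps 1–6 or 7–12, then 13–21).

Steps most likely to fail:

1. Step 20. Intermolecular coupling may outrun ring closure and give oligomers. Tin-to-palladium transfer from the hindered trisubstituted alkenylstannane may be slow enough for protodestannylation or for ionisation of the allylic acetates to compete. The fallback closes the same C9–C10 bond from a tin-free bis-electrophile with nickel. It sets out from 27, which is acetylated (Ac2O, pyridine, DMAP) to the diacetate alkenyl iodide F1. DDQ in buffered CH2Cl2 then frees the C10 allylic alcohol F2, and CBr4/PPh3 converts it into the allylic bromide F3. Stoichiometric Ni(cod)2 (zerovalent nickel) in DMF at high dilution should insert into the C10–Br bond to give the η3-allylnickel bromide, which couples with the C9 alkenyl iodide at the unsubstituted allyl terminus. The fallback comes back to the route at 33.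

2. Step 13. The alpha-aminooxy aldehyde may epimerise at C2 or lose its N–O bond under the basic olefination conditions, and the alpha-branched phosphonate may give incomplete E selectivity. The fallback uses an acyloxy group and a base-free Wittig reaction. It sets out from 12, which is alpha-benzoyloxylated with dibenzoyl peroxide and catalytic (R)-alpha,alpha-diphenylprolinol trimethylsilyl ether to the (2R,3R)-2-(benzoyloxy) aldehyde F4. The (R)-configured catalyst shields the enamine face opposite to the one reached under L-proline hydrogen bonding, so oxygen should arrive on the same face as in step 13. Separately, iodide 22 is isolated from 20 (NaI, acetone) and alkylates ethyl (triphenylphosphoranylidene)acetate (2 equiv, one acting as base) to give the stabilised phosphorane F5. Wittig reaction of F4 with F5 in toluene should give the E gamma-benzoyloxy enoate F6. i-Bu2AlH then cleaves the ethyl ester and the benzoate together, and the fallback comes back to the route at 27.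

3. Step 16. The newly formed stannane may couple with unreacted iodide (Stille-type homocoupling), or the iodide may be lost by reduction. The fallback replaces palladium by lithium–iodine exchange. It sets out from 27, which is silylated with Me3SiCl/imidazole to the bis(trimethylsilyl) ether F7. t-BuLi (2.1 equiv) in Et2O at −78 °C followed directly by Bu3SnCl should give the alkenylstannane F8 with retention; the cold, immediate quench is meant to forestall silyl migration from O7 to C9. K2CO3 in MeOH at 0 °C removes the two trimethylsilyl ethers and keeps the triethylsilyl ether, and the fallback comes back to the route at 28.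

Further compounds
F1 | step 20 | (2E,4S,5R,8E)-2-[(3S,4Z)-5-iodo-4-methyl-3-(triethylsilyloxy)pent-4-en-1-yl]-10-[(4-methoxybenzyl)oxy]-8-methyl-5-(prop-1-en-2-yl)deca-2,8-diene-1,4-diyl diacetate | COc1ccc(COC/C=C(C)/CC[C@H](C(C)=C)[C@@H](OC(C)=O)/C=C(COC(C)=O)\CC[C@H](O[Si](CC)(CC)CC)/C(C)=C\I)cc1
F2 | step 20 | (2E,4S,5R,8E)-10-hydroxy-2-[(3S,4Z)-5-iodo-4-methyl-3-(triethylsilyloxy)pent-4-en-1-yl]-8-methyl-5-(prop-1-en-2-yl)deca-2,8-diene-1,4-diyl diacetate | OC/C=C(C)/CC[C@H](C(C)=C)[C@@H](OC(C)=O)/C=C(COC(C)=O)\CC[C@H](O[Si](CC)(CC)CC)/C(C)=C\I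
F3 | step 20 | (2E,4S,5R,8E)-10-bromo-2-[(3S,4Z)-5-iodo-4-methyl-3-(triethylsilyloxy)pent-4-en-1-yl]-8-methyl-5-(prop-1-en-2-yl)deca-2,8-diene-1,4-diyl diacetate | BrC/C=C(C)/CC[C@H](C(C)=C)[C@@H](OC(C)=O)/C=C(COC(C)=O)\CC[C@H](O[Si](CC)(CC)CC)/C(C)=C\I
F4 | step 13 | (2R,3R,6E)-2-(benzoyloxy)-8-[(4-methoxybenzyl)oxy]-6-methyl-3-(prop-1-en-2-yl)oct-6-enal | COc1ccc(COC/C=C(C)/CC[C@H](C(C)=C)[C@@H](OC(=O)c2ccccc2)C=O)cc1
F5 | step 13 | ethyl (5S,6Z)-7-iodo-6-methyl-5-(triethylsilyloxy)-2-(triphenylphosphoranylidene)hept-6-enoate | CCOC(=O)C(CC[C@H](O[Si](CC)(CC)CC)/C(C)=C\I)=P(c1ccccc1)(c1ccccc1)c1ccccc1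
F6 | step 13 | ethyl (2E,4S,5R,8E)-4-(benzoyloxy)-2-[(3S,4Z)-5-iodo-4-methyl-3-(triethylsilyloxy)pent-4-en-1-yl]-10-[(4-methoxybenzyl)oxy]-8-methyl-5-(prop-1-en-2-yl)deca-2,8-dienoate | COc1ccc(COC/C=C(C)/CC[C@H](C(C)=C)[C@@H](OC(=O)c2ccccc2)/C=C(C(=O)OCC)\CC[C@H](O[Si](CC)(CC)CC)/C(C)=C\I)cc1
F7 | step 16 | bis(trimethylsilyl) ether of 27 at O2 and O18 | COc1ccc(COC/C=C(C)/CC[C@H](C(C)=C)[C@@H](O[Si](C)(C)C)/C=C(CO[Si](C)(C)C)\CC[C@H](O[Si](CC)(CC)CC)/C(C)=C\I)cc1
F8 | step 16 | bis(trimethylsilyl) ether of 28 at O2 and O18 | COc1ccc(COC/C=C(C)/CC[C@H](C(C)=C)[C@@H](O[Si](C)(C)C)/C=C(CO[Si](C)(C)C)\CC[C@H](O[Si](CC)(CC)CC)/C(C)=C\[Sn](CCCC)(CCCC)CCCC)cc1
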